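79.2% of the G that larch shows at its last reading already stood after 5.00 h, at a loading of 4 mol%. We shall turn that rise into a time and read the flasks by it.

| setting | larch | cedar | winter | summer | dawn | spring |
|---|---|---|---|---|---|---|
| Z | 3 M | 3 M | 3.0 M | 3.0 M | 3.0 M | 3.0 M |
| D | 0.15 M | 0.15 M | 0.150 M | 0.150 M | 0.150 M | 0.150 M |
| J | 4 mol% | 33 mol% | 3 mol% | 6 mol% | 12 mol% | 25 mol% |
| remark | run made earlier | run made earlier |  |  |  |  |
| time |  |  | 20 h | 20 h | 20 h | 20 h |

- larch (time / h: G / %, Z / %): 5.00: 10.3, 66.3; 10.0: 12.3, 59.5; 15.0: 12.3, 55.6; 20.0: 13.0, 56.2
- cedar (time / h: G / %, Z / %): 2.50: 15.7, 67.0; 8.00: 14.3, 59.8; 12.0: 12.9, 57.4; 20.0: 12.5, 56.8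

(each reading ± 0.5 percentage points)

- a reading or a percentage of G counts all its forms, free or not
- "hardly changes" means that all values lie within two and a half points (for a concentration: within two and a half percent of the largest)
- a reading of Z is of its free form alone

* amount of G at the end, in percent of the Z charged for winter, summer, dawn, spring, in this order
* the course of these numbers from the first flask to the last (falls, then rises / falls all the way / rises, then falls / rises all the way / hardly changes)

Read down the G column of larch: it reaches 12.3% by 10.0 h and ends at 13.0%. If we take the early rise as a first-order approach to that last reading, its half-life is 2.21 h. Suppose J is not used up. Then the exchange of Z and G is pseudo-first-order, and its half-life should shrink in step with the loading. The product of loading and half-life is then 0.0882 h, and we call it the settling dose.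

Now read cedar against it. The settling dose gives cedar a half-life of 0.267 h, so its first reading at 2.50 h should already lie past the exchange. It does: G stands at 15.7% and then falls with Z. The ratio of G to Z reads 0.234 there and 0.220 at the end, while larch ends at 0.231. The last G readings of the two runs differ by 0.5 percentage points, with a scatter of 0.5 points per reading.

Winter has the lowest loading of the four, and there the settling dose gives 2.94 h, which is shorter than the 20 h of the run. That is 6.80 half-lives, so our own reckoning commits to a flat row at the level of those two last readings.

The forecast gives 12.6%, 12.7%, 12.7% and 12.7%, with the course hardly changes, on this ground: “The end state therefore looks independent of J.”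

The flasks end at 12.2%, 12.3%, 12.3% and 12.3% of G, with each L counted as one G, and the course is the forecast's: hardly changes.

    Z + J ⇌ G + J, rate k1*[Z]*[J] forward; the back reaction follows from the equilibrium constant (K = 0.150, k = 0.360 L mol⁻¹ h⁻¹)
    G ⇌ Q (K = 2.90, k = 0.0120 h⁻¹)
    Q ⇌ Z (k = 0.110 h⁻¹)
    Z + D → X (k = 0.280 L mol⁻¹ h⁻¹)
    Z + G ⇌ L, settled at all times (K = 0.270 L mol⁻¹)

In winter the relaxation half-life of Z and free G by the J step alone, both ways together, is 2.79 h at 20.0 h, short against the 20 h of the run. The settling dose gives spring, at 25 mol%, an estimated half-life of 0.353 h, and the end G of spring answers to the loading with a local order of −0.0014.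

(All runs come from a simulation on assumed constants; noise was put on by code.)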